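The route rests on tracing the cis C2–H/C3–H pair of the dihydrofuran ring back to a benzofuran-3(2H)-one-2-carboxylate. C3 is a benzylic carbinol carbon and C2 sits between ring oxygen O1 and an sp2 carbon, so in the keto ester the C2–H epimerises through the aromatic 3-hydroxybenzofuran enol. A chiral Ru transfer-hydrogenation catalyst reduces the C3 ketone under dynamic kinetic resolution and fixes both ring stereocentres, cis, in one operation. Its precursor is the racemic 5-bromo-6,7-dimethoxy keto ester from a Dieckmann closure, bromine standing in for the acetyl group. Ester, bromide and carbinol then become isopropenyl, acetyl and angelate.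

Key step: step 6

Remark on the chemistry: the (S,S)-TsDPEN ligand is assumed to give the 3R carbinol, following the usual aryl/alkyl facial model for fused aryl ketones. The configuration would be checked by Mosher ester analysis, and the (R,R) catalyst used without other change if the sense proved opposite.

Step 1
Reactants: 1 2,3,4-trimethoxybenzoic acid
Product: 2 methyl 2,3,4-trimethoxybenzoate
Conditions: MeOH, H2SO4 (cat.), reflux
Reagents that add atoms: methanol, CO
Why: Fischer esterification in excess methanol converts the acid into the methyl ester, whose carbonyl serves as the chelating handle for the next step.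

Step 2
Reactants: 2 methyl 2,3,4-trimethoxybenzoate
Product: 4 methyl 2-hydroxy-3,4-dimethoxybenzoate, via aryl dichloroborinate 3 (not isolated)
Conditions: BCl3 (1.1 equiv), CH2Cl2, −10 to 0 °C; then H2O
Reagents that add atoms: none
Why: Chelation-directed Lewis acid ether cleavage, in which BCl3 bridges the ester carbonyl and the neighbouring 2-methoxy oxygen so that chloride removes only that methyl group and the 3- and 4-methoxy groups remain.

Step 3
Reactants: 4 methyl 2-hydroxy-3,4-dimethoxybenzoate
Product: 5 methyl 5-bromo-2-hydroxy-3,4-dimethoxybenzoate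
Conditions: NBS (1.05 equiv), MeCN, 0 °C to rt
Reagents that add atoms: N-bromosuccinimide, O=C1CCC(=O)N1Br
Why: Electrophilic aromatic bromination should go to C5, which is para to the phenol and ortho to the 4-methoxy group, whereas C6 lies ortho to the ester and is much less activated.

Step 4
Reactants: 5 methyl 5-bromo-2-hydroxy-3,4-dimethoxybenzoate; 6 methyl bromoacetate
Product: 7 methyl 5-bromo-3,4-dimethoxy-2-(2-methoxy-2-oxoethoxy)benzoate
Conditions: K2CO3, DMF, 50 °C
Reagents that add atoms: none
Why: Williamson ether synthesis, the phenoxide generated by carbonate in a dipolar solvent displacing bromide from the activated primary α-bromo ester.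

Step 5
Reactants: 7 methyl 5-bromo-3,4-dimethoxy-2-(2-methoxy-2-oxoethoxy)benzoate
Product: 8 methyl 5-bromo-6,7-dimethoxy-3-oxo-2,3-dihydro-1-benzofuran-2-carboxylate (racemic at C2, largely present as the 3-hydroxybenzofuran enol)
Conditions: NaOMe (1.5 equiv), MeOH/THF, 0 to 50 °C; then cold 1 M HCl
Reagents that add atoms: none
Why: Dieckmann condensation, in which the glycolate α-carbanion acylates itself on the neighbouring aryl ester in a 5-exo-trig closure that is driven by deprotonation of the product β-keto ester, with methoxide matching both esters so that no transesterification can arise.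

Step 6
Reactants: 8 methyl 5-bromo-6,7-dimethoxy-3-oxo-2,3-dihydro-1-benzofuran-2-carboxylate
Product: 9 methyl (2S,3R)-5-bromo-3-hydroxy-6,7-dimethoxy-2,3-dihydro-1-benzofuran-2-carboxylate (cis)
Conditions: RuCl[(S,S)-TsDPEN](p-cymene) (1 mol %), HCO2H/Et3N (5:2), CH2Cl2, 30 °C
Reagents that add atoms: none
Why: This is a Noyori–Ikariya asymmetric transfer hydrogenation with dynamic kinetic resolution: the 18-electron Ru hydride formed from formate passes hydride to C3 and the ligand N–H proton to the carbonyl oxygen of the keto tautomer through an outer-sphere six-membered transition state, creating the C3–H bond. The closest known reaction type is the cis-selective transfer hydrogenation of benzo-fused cyclic α-substituted β-keto esters and of 2-substituted benzofuran-3(2H)-ones with this catalyst family. No ring is closed in this step. C3 is controlled by the catalyst, whose η6-arene holds the fused benzo ring through a CH–π contact and thereby selects one carbonyl face, while C2 is controlled by the substrate and by kinetics, since hydride arrives anti to the C2 ester and only the 2S ketone is reduced quickly, placing hydroxyl and ester cis. The step needs enantioface selectivity at C3 and C2 epimerisation faster than reduction, and the doubly activated C2–H (ketone, ester, aromatic enol) secures the latter in the triethylammonium formate medium. Chemoselectivity is built in, because with bromine in place of the acetyl group the C3 ketone is the only reducible carbonyl, and dilution in CH2Cl2 at mild temperature limits acid-promoted loss of water from the product.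

Step 7
Reactants: 9 methyl (2S,3R)-5-bromo-3-hydroxy-6,7-dimethoxy-2,3-dihydro-1-benzofuran-2-carboxylate; 10 methylmagnesium bromide
Product: 12 (2S,3R)-5-bromo-2-(2-hydroxypropan-2-yl)-6,7-dimethoxy-2,3-dihydro-1-benzofuran-3-ol (cis diol), via methyl ketone 11 (not isolated)
Conditions: MeMgBr (4.5 equiv), THF, −40 to 0 °C; then ice-water
Reagents that add atoms: none
Why: Double Grignard addition to an ester, in which the first equivalent turns the C3 hydroxyl into a magnesium alkoxide that cannot leave and so blocks E1cB loss toward the aromatic benzofuran, and two further equivalents take the activated α-aryloxy ester through the methyl ketone to the tertiary carbinol without touching the aryl bromide or either stereocentre.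

Step 8
Reactants: 12 (2S,3R)-5-bromo-2-(2-hydroxypropan-2-yl)-6,7-dimethoxy-2,3-dihydro-1-benzofuran-3-ol; 13 tributyl(1-ethoxyvinyl)stannane
Product: 15 1-[(2S,3R)-3-hydroxy-2-(2-hydroxypropan-2-yl)-6,7-dimethoxy-2,3-dihydro-1-benzofuran-5-yl]ethan-1-one, via aryl enol ether 14 (not isolated)
Conditions: Pd(PPh3)4 (5 mol %), toluene, 95 °C; then PPTS (cat.), acetone/H2O, 0 °C
Reagents that add atoms: water, O
Why: Stille cross-coupling followed by enol ether hydrolysis, zerovalent palladium inserting into the C5–Br bond and taking the 1-ethoxyvinyl group from tin under neutral, base-free conditions that tolerate both free hydroxyls, after which the highly acid-labile aryl enol ether is unmasked to the acetyl group by a trace of PPTS well before the benzylic carbinol can ionise.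

Step 9
Reactants: 15 1-[(2S,3R)-3-hydroxy-2-(2-hydroxypropan-2-yl)-6,7-dimethoxy-2,3-dihydro-1-benzofuran-5-yl]ethan-1-one; 16 angelic acid, (Z)-2-methylbut-2-enoic acid
Product: 18 (2S,3R)-5-acetyl-2-(2-hydroxypropan-2-yl)-6,7-dimethoxy-2,3-dihydro-1-benzofuran-3-yl (Z)-2-methylbut-2-enoate, via angelic trichlorobenzoic mixed anhydride 17 (not isolated)
Conditions: 2,4,6-trichlorobenzoyl chloride, Et3N, toluene, rt; then 15, 65 °C
Reagents that add atoms: none
Why: Yamaguchi-type esterification through a preformed mixed anhydride, whose shielded 2,4,6-trichlorobenzoyl carbonyl steers the secondary benzylic alcohol onto the angeloyl carbonyl while the tertiary alcohol is too hindered to compete, and the absence of a nucleophilic catalyst that could add reversibly to the enoate preserves the Z geometry.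

Step 10
Reactants: 18 (2S,3R)-5-acetyl-2-(2-hydroxypropan-2-yl)-6,7-dimethoxy-2,3-dihydro-1-benzofuran-3-yl (Z)-2-methylbut-2-enoate
Product: 20 (2R,3R)-5-acetyl-6,7-dimethoxy-2-(prop-1-en-2-yl)-2,3-dihydro-1-benzofuran-3-yl (Z)-2-methylbut-2-enoate, via tertiary sulfamate salt 19 (not isolated)
Conditions: Burgess reagent (methyl N-(triethylammoniosulfonyl)carbamate, 2 equiv), toluene, rt to 50 °C
Reagents that add atoms: none
Why: Burgess dehydration, the tertiary alcohol forming a sulfamate that collapses by syn Ei elimination under neutral conditions and takes one of six methyl hydrogens in preference to the single C2–H (which would give a crowded tetrasubstituted enol ether), so that the isopropenyl group appears with the angelate, the ketone and both stereocentres untouched and C2 changes from S to R in name only.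

Compound list
1 | 2,3,4-trimethoxybenzoic acid | COc1ccc(C(=O)O)c(OC)c1OC | starting material
2 | methyl 2,3,4-trimethoxybenzoate | COC(=O)c1ccc(OC)c(OC)c1OC | intermediate
3 | methyl 2-[(dichloroboranyl)oxy]-3,4-dimethoxybenzoate (boron chelated by the ester carbonyl; not isolated) | COC(=O)c1ccc(OC)c(OC)c1OB(Cl)Cl | intermediate
4 | methyl 2-hydroxy-3,4-dimethoxybenzoate | COC(=O)c1ccc(OC)c(OC)c1O | intermediate
5 | methyl 5-bromo-2-hydroxy-3,4-dimethoxybenzoate | COC(=O)c1cc(Br)c(OC)c(OC)c1O | intermediate
6 | methyl bromoacetate | COC(=O)CBr | starting material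
7 | methyl 5-bromo-3,4-dimethoxy-2-(2-methoxy-2-oxoethoxy)benzoate | COC(=O)COc1c(OC)c(OC)c(Br)cc1C(=O)OC | intermediate
8 | methyl 5-bromo-6,7-dimethoxy-3-oxo-2,3-dihydro-1-benzofuran-2-carboxylate (racemic, C2 labile, drawn as the keto tautomer) | COC(=O)C1Oc2c(OC)c(OC)c(Br)cc2C1=O | intermediate
9 | methyl (2S,3R)-5-bromo-3-hydroxy-6,7-dimethoxy-2,3-dihydro-1-benzofuran-2-carboxylate (cis) | COC(=O)[C@H]1Oc2c(cc(Br)c(OC)c2OC)[C@H]1O | intermediate
10 | methylmagnesium bromide | C[Mg]Br | starting material
11 | 1-[(2S,3R)-5-bromo-3-hydroxy-6,7-dimethoxy-2,3-dihydro-1-benzofuran-2-yl]ethan-1-one (present as its magnesium alkoxide; not isolated) | CC(=O)[C@H]1Oc2c(cc(Br)c(OC)c2OC)[C@H]1O | intermediate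
12 | (2S,3R)-5-bromo-2-(2-hydroxypropan-2-yl)-6,7-dimethoxy-2,3-dihydro-1-benzofuran-3-ol (cis diol) | CC(C)(O)[C@H]1Oc2c(cc(Br)c(OC)c2OC)[C@H]1O | intermediate
13 | tributyl(1-ethoxyvinyl)stannane | CCOC(=C)[Sn](CCCC)(CCCC)CCCC | starting material
14 | (2S,3R)-5-(1-ethoxyethenyl)-2-(2-hydroxypropan-2-yl)-6,7-dimethoxy-2,3-dihydro-1-benzofuran-3-ol (not isolated) | CC(C)(O)[C@H]1Oc2c(cc(C(=C)OCC)c(OC)c2OC)[C@H]1O | intermediate
15 | 1-[(2S,3R)-3-hydroxy-2-(2-hydroxypropan-2-yl)-6,7-dimethoxy-2,3-dihydro-1-benzofuran-5-yl]ethan-1-one | CC(C)(O)[C@H]1Oc2c(cc(C(C)=O)c(OC)c2OC)[C@H]1O | intermediate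
16 | angelic acid, (Z)-2-methylbut-2-enoic acid | C/C=C(/C)C(=O)O | starting material
17 | (Z)-2-methylbut-2-enoic 2,4,6-trichlorobenzoic anhydride (not isolated) | C/C=C(/C)C(=O)OC(=O)c1c(Cl)cc(Cl)cc1Cl | intermediate
18 | (2S,3R)-5-acetyl-2-(2-hydroxypropan-2-yl)-6,7-dimethoxy-2,3-dihydro-1-benzofuran-3-yl (Z)-2-methylbut-2-enoate | CC(C)(O)[C@H]1Oc2c(cc(C(C)=O)c(OC)c2OC)[C@H]1OC(=O)/C(C)=C\C | intermediate
19 | triethylammonium N-(methoxycarbonyl)sulfamate ester of 18 at the tertiary oxygen (not isolated) | COC(=O)[N-]S(=O)(=O)OC(C)(C)[C@H]1Oc2c(cc(C(C)=O)c(OC)c2OC)[C@H]1OC(=O)/C(C)=C\C.CC[NH+](CC)CC | intermediate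
20 | (2R,3R)-5-acetyl-6,7-dimethoxy-2-(prop-1-en-2-yl)-2,3-dihydro-1-benzofuran-3-yl (Z)-2-methylbut-2-enoate | C=C(C)[C@H]1Oc2c(cc(C(C)=O)c(OC)c2OC)[C@H]1OC(=O)/C(C)=C\C | target

Total step count: 10
Longest linear sequence: 10 steps (1 to 20)

Steps most likely to fail

Step 6. The keto ester may sit almost wholly as the aromatic enol, so hydride transfer could be slow. Enantioface discrimination could be incomplete. The cis hydroxy ester could also lose water toward the aromatic benzofuran ester in the formic acid medium. The fallback replaces the catalytic stereoconvergent reduction by a substrate-controlled reduction and an enzymatic resolution, setting out from 8. NaBH4 in MeOH/THF at −40 °C should deliver hydride anti to the ester and give the racemic cis hydroxy ester, that is 9 together with its mirror image methyl (2R,3S)-5-bromo-3-hydroxy-6,7-dimethoxy-2,3-dihydro-1-benzofuran-2-carboxylate F1. Kinetic resolution with Candida antarctica lipase B and vinyl acetate in MTBE at 30 °C is expected to acetylate the 3S enantiomer (Kazlauskas rule, fused arene as the large group). This would give methyl (2R,3S)-3-acetoxy-5-bromo-6,7-dimethoxy-2,3-dihydro-1-benzofuran-2-carboxylate F2 and leave the free alcohol, which is separated by chromatography and rejoins the route at 9.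

Step 10. Activating the tertiary alcohol next to a benzylic acyloxy group may lead to ionisation or participation of the angelate, with aromatisation by loss of angelic acid. Elimination may also run toward C2–H instead of a methyl group. The fallback moves the dehydration ahead of the acylation and sets out from 15. TESCl and imidazole in DMF at 0 °C should silylate only the secondary hydroxyl, giving 1-[(2S,3R)-2-(2-hydroxypropan-2-yl)-6,7-dimethoxy-3-(triethylsilyloxy)-2,3-dihydro-1-benzofuran-5-yl]ethan-1-one F3. SOCl2 and pyridine in CH2Cl2 at −20 °C then dehydrate the tertiary alcohol by an E2 path through the chlorosulfite, next to a silyl ether that neither leaves nor participates. This gives 1-[(2R,3R)-6,7-dimethoxy-2-(prop-1-en-2-yl)-3-(triethylsilyloxy)-2,3-dihydro-1-benzofuran-5-yl]ethan-1-one F4. Bu4NF buffered with AcOH in THF at 0 °C frees 1-[(2R,3R)-3-hydroxy-6,7-dimethoxy-2-(prop-1-en-2-yl)-2,3-dihydro-1-benzofuran-5-yl]ethan-1-one F5. F5 is esterified with 16 through the mixed anhydride 17 under the conditions of step 9 and returns to the route at 20.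

Step 9. Acylation of the crowded cis carbinol may be slow, and on prolonged warming the Z double bond may drift to the E (tiglate) geometry or the benzylic carbon may ionise. The fallback builds the Z alkene on the substrate instead of transferring it, setting out from 15. Carbodiimide coupling (EDC·HCl, DMAP cat., CH2Cl2, 0 °C) with 2-[bis(2,2,2-trifluoroethoxy)phosphoryl]propanoic acid, a saturated acid with no alkene geometry to lose, should give (2S,3R)-5-acetyl-2-(2-hydroxypropan-2-yl)-6,7-dimethoxy-2,3-dihydro-1-benzofuran-3-yl 2-[bis(2,2,2-trifluoroethoxy)phosphoryl]propanoate F6 as a mixture of epimers at the phosphorus-bearing carbon. Still–Gennari olefination with acetaldehyde (KN(SiMe3)2, 18-crown-6, THF, −78 °C) then forms the Z-trisubstituted enoate and returns to the route at 18.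

Further compounds
F1 | step 6 | methyl (2R,3S)-5-bromo-3-hydroxy-6,7-dimethoxy-2,3-dihydro-1-benzofuran-2-carboxylate | COC(=O)[C@@H]1Oc2c(cc(Br)c(OC)c2OC)[C@@H]1O
F2 | step 6 | methyl (2R,3S)-3-acetoxy-5-bromo-6,7-dimethoxy-2,3-dihydro-1-benzofuran-2-carboxylate | COC(=O)[C@@H]1Oc2c(cc(Br)c(OC)c2OC)[C@@H]1OC(C)=O
F3 | step 10 | 1-[(2S,3R)-2-(2-hydroxypropan-2-yl)-6,7-dimethoxy-3-(triethylsilyloxy)-2,3-dihydro-1-benzofuran-5-yl]ethan-1-one | CC(C)(O)[C@H]1Oc2c(cc(C(C)=O)c(OC)c2OC)[C@H]1O[Si](CC)(CC)CC
F4 | step 10 | 1-[(2R,3R)-6,7-dimethoxy-2-(prop-1-en-2-yl)-3-(triethylsilyloxy)-2,3-dihydro-1-benzofuran-5-yl]ethan-1-one | C=C(C)[C@H]1Oc2c(cc(C(C)=O)c(OC)c2OC)[C@H]1O[Si](CC)(CC)CC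
F5 | step 10 | 1-[(2R,3R)-3-hydroxy-6,7-dimethoxy-2-(prop-1-en-2-yl)-2,3-dihydro-1-benzofuran-5-yl]ethan-1-one | C=C(C)[C@H]1Oc2c(cc(C(C)=O)c(OC)c2OC)[C@H]1O
F6 | step 9 | (2S,3R)-5-acetyl-2-(2-hydroxypropan-2-yl)-6,7-dimethoxy-2,3-dihydro-1-benzofuran-3-yl 2-[bis(2,2,2-trifluoroethoxy)phosphoryl]propanoate | CC(C)(O)[C@H]1Oc2c(cc(C(C)=O)c(OC)c2OC)[C@H]1OC(=O)C(C)P(=O)(OCC(F)(F)F)OCC(F)(F)F
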